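**The leftover.** After 98 h the zeta run still holds 0.0268 M of starting material unturned, so a molecule charged there has a chance of 46.4% of having become product. The eta flask asks for that same chance at a smaller charge.

| flask | starting material | free catalyst | time |
|---|---|---|---|
| zeta | 0.0500 M | 0.00100 M |  |
| gamma | 0.0750 M | 0.00100 M |  |
| delta | 0.0500 M | 0.00150 M |  |
| eta | 0.0170 M | 3.30 × 10⁻⁴ M | 98 h |

- zeta run (time / h: [product] / M): 5.6: 6 × 10⁻⁴; 17: 0.0028; 32: 0.0059; 51: 0.0087; 73: 0.0150; 98: 0.0232
- gamma run (time / h: [product] / M): 5.6: 6 × 10⁻⁴; 17: 0.0027; 32: 0.0067; 51: 0.0139; 73: 0.0238; 98: 0.0371
- delta run (time / h: [product] / M): 5.6: 0.0020; 17: 0.0035; 32: 0.0075; 51: 0.0122; 73: 0.0193; 98: 0.0285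

(each reading ± 5 × 10⁻⁴ M)

* the exponent of [starting material] in the starting rate at the charge of the zeta run (at the point where two percent of the starting material have become product) (one fixed amount of product, the same in the runs compared)
* the exponent of [free catalyst] in the starting rate at the charge of the zeta run (at the point where two percent of the starting material have become product)
* product in the eta run at 98 h, as a share of the starting material charged

- Overall: starting material -> product, with free catalyst as catalyst.
- Constant volume, constant temperature.
- What is held in complexes is read along with the free species.
- An order is taken over about fifteen percent of the charge, up and down.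

**Shrink factor.** The gamma run turns a share of 49.5% and the delta run 57.0% at that time. Each differs from the zeta run in one charge, so each gives an exponent of the share: 0.158 in starting material and 0.507 in free catalyst. These are not the starting-rate orders asked for. The eta charges are each about a third of the zeta charges, and raising those two ratios to these exponents and multiplying gives 0.481, the shrink factor: the part of a zeta molecule's chance that a molecule in the eta flask keeps at 98 h. The reckoning here therefore reads 22.3% for the eta run.

The same steps on the readings at 73 h give 0.432, so the number does not drift far with time. But the eta charge of starting material lies below that of every run, and that stretch remains untested.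

**The forecast.** It gives exponents of 0.1 and 0.7 and a share of 38%, higher than the reckoning here, and it warns: “This extrapolation assumes saturation still holds at low substrate, so it is uncertain.”

**The flask.** The exponents are 0.56 in starting material and 0.47 in free catalyst. The eta run reaches 32.6%, so its shrink factor is 0.703, above the 0.481 reckoned.

    2 free catalyst ⇌ catalyst dimer, settled at all times (82000 M⁻¹)
    free catalyst + starting material → product + free catalyst (219.6 M⁻¹ h⁻¹)
    2 starting material ⇌ idle substrate dimer, settled at all times (290.0 M⁻¹)
    starting material + product → 2 product (1.746 M⁻¹ h⁻¹)

The idle substrate dimer, a resting state of the starting material, is the main reason for that share. The same eta run without this tying up reaches 91.3%, a shrink factor of 1.97 against the zeta share as it stands. The difference of 59 percentage points is 87% of what is missing.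

(The runs come from a simulation on assumed constants; noise was put on by code.)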